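## Analysis of the target

Target 20 is a daucane diester. Cyclopentane ring A (C1–C5) is trans-fused along the C1–C5 bond to cycloheptene ring B (C1, C5, C6, C7, C8, C9, C10), which carries the C8=C9 double bond and a methyl group on C8.

The five stereocentres are contiguous:
- C1 is quaternary with a β-methyl group.
- C5 bears an α-hydrogen.
- C4 is a tertiary carbinol (β-OH, α-isopropyl).
- C6 bears the α-veratrate, which is equatorial.
- C10 bears the α-angelate, which is axial, allylic and neopentyl.

The C4 hydroxyl therefore lies on the face of the angular methyl group, and both ester oxygens lie on the opposite face. A hydride would attack a C10 ketone from the open α face and give the wrong epimer. At C10, oxygen and not hydrogen must therefore arrive from the α face.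

Three groups are sensitive:
- The Z-configured angelate isomerises to the tiglate.
- The allylic C10–O bond can ionise.
- Any C6 ketone on the way is an aldol of C4, open to retro-aldol cleavage, dehydration and epimerisation at C5.

The hardest element is the C1–C5 bond. It is shared by both rings and joins a quaternary carbon to a methine flanked by two oxygenated carbons.

The feature exploited here is the array C1(CH3)–C5(H)–C6(O), which is the retron of a 1,2-shift of C1 from C6 to C5. If the C1–C5 bond is replaced by a C1–C6 bond, rings A and B become two six-membered rings. C4, C6 and C10 then fall on the three carbonyl carbons of a Wieland–Miescher-type triketone.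

## Retrosynthetic reasoning

**The two esters.** The C10–O acyl bond of 20 is cut last, giving 17 and the activated acid 19 (from 18). The angelate is the most fragile group and C10–OH the least reactive hydroxyl. The C6–O acyl bond of 17 is cut next, giving triol 15 and acid chloride 16. In 15 the equatorial C6 hydroxyl is the only unhindered one, so no protecting group is needed.

**The C6 carbinol.** Triol 15 comes from ketone 14. The β-hydroxyl on C4 is 1,3 to C6 and sits on the face from which hydride must come. A hydroxyl-directed reduction therefore sets C6.

**The C10–O bond and the C8=C9 position.** Ketone 14 is a δ-hydroxy-β,γ-enone, the product of reductive opening of the vinylogous epoxy ketone 13. Epoxide 13 comes from the linear dienone 12 by epoxidation of the distal double bond from the face opposite the angular methyl group. This delivers oxygen, not hydrogen, to C10, and the same operation moves the ring double bond to C8=C9.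

**Dehydrogenation.** Dienone 12 comes from ketone 11. Only the C7–C8 bond can be desaturated. The C8 stereocentre disappears, so its configuration in all earlier compounds is irrelevant.

**Key disconnection.** In 11 the C1–C5 bond is cut and C1 is reconnected to C6, which leads to the cis-decalin hydroxy mesylate 10.
- This cut removes the seven-membered ring, the trans ring fusion and the hindered C1–C5 bond at once.
- Other cuts in ring B leave a fully substituted cyclopentane still to be made.
- The forward step must move one specific bond with inversion at C5 and retention at C1. It must also leave the neighbouring tertiary carbinol alone.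

**The cis-diol.** Mesylate 10 comes from triol 9, and 9 from allylic alcohol 8 by syn dihydroxylation on the face of its own hydroxyl. That hydroxyl, later C4–OH, is used three times. It directs this oxidation, directs the reduction of 14, and stays in the target.

**Isopropyl group and C1=C2 bond.** Dienol 8 comes from hydrazone 6 in one flask, by carbonyl addition of an isopropyl nucleophile at C6 and conversion of the C1 hydrazone into the alkene. Hydrazone 6 comes from enedione 5. The former C1 carbonyl thus marks the carbon that receives the α-oxygen in 13.

**The decalin.** Enedione 5 comes from the achiral triketone 4 by a desymmetrising aldol condensation that creates the single controlling stereocentre. Triketone 4 comes from dione 2 and enone 3, and 2 from commercial dione 1.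

## Alternatives that were turned down

Alternative 1: The textbook route is ring-closing metathesis of the C8=C9 bond.
- Forward key step: diene triol A1, or a protected form, is treated with second-generation Grubbs catalyst to give 15.
- A1 already contains all five stereocentres, so the ring closure creates none.
- Both carbinol side chains on the cyclopentane need separate carbonyl additions under acyclic control, one of them next to the quaternary carbon.
- The closure forms a trisubstituted alkene beside a neopentyl allylic carbinol.
- Three hydroxyl groups must be told apart by protecting groups.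

Alternative 2: The C4–C5 bond is closed by an intramolecular aldol reaction.
- Forward key step: the C5 enolate of cycloheptenone diketone A2 adds to the side-chain isopropyl ketone to give 14.
- A chelated transition state would set C4 and C5 well.
- The seven-membered ring with the vicinal C1/C10 pair remains to be built, which is the main difficulty.
- In A2 the C7 methylene is both α to the ketone and allylic. Enolisation there, and drift of the double bond into conjugation, should outrun enolisation at C5.

Alternative 3: A single carbon, C7, is inserted into a six-membered ring.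
- Forward key step: diazoalkane homologation of trans-hydrindenone A3 to 14.
- The step requires migration of the sp2 carbon C8 in preference to the sp3 carbon C5.
- The carbonyl group is a poorly electrophilic cross-substituted enone.
- A3 keeps the same four stereocentres and a strained trans-hydrindane, so the precursor is no simpler than the product.

Key step: step 8

Remark on conventions:
- Decalins 5–10 carry naphthalene numbering and hydroazulenes 11–20 carry daucane numbering.
- Decalin C8a, C8, C7, C6, C5, C4a, C4, C3, C2 and C1 become C1 to C10 in that order.
- β is the face of the angular methyl group.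
- In the decalins, ring C is C4a–C5–C6–C7–C8–C8a and ring D is C1–C2–C3–C4–C4a–C8a.
- Compounds 4–11 are drawn as the expected major C-methyl epimer. The other epimer follows the same steps and converges at 12.

## Steps

Step 1
Reactants: 1 5-methylcyclohexane-1,3-dione
Product: 2 2,5-dimethylcyclohexane-1,3-dione
Conditions: MeI, NaOH, H2O–dioxane, reflux
Reagents that add atoms: iodomethane, CI
Why: C-alkylation of the stabilised 1,3-dione enolate at C2, the standard entry to 2-alkyl-1,3-diones; no lasting stereocentre is formed.

Step 2
Reactants: 2 2,5-dimethylcyclohexane-1,3-dione; 3 but-3-en-2-one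
Product: 4 trans-2,5-dimethyl-2-(3-oxobutyl)cyclohexane-1,3-dione
Conditions: Et3N (cat.), neat, 23 °C
Reagents that add atoms: none
Why: Michael addition of the dione to the enone; axial attack opposite the ring flap should favour the isomer with the two methyl groups trans. Either isomer is usable because this carbon (later C8) becomes sp2 in step 9.

Step 3
Reactants: 4 trans-2,5-dimethyl-2-(3-oxobutyl)cyclohexane-1,3-dione
Product: 5 (3R,8aS)-3,8a-dimethyl-3,4,8,8a-tetrahydronaphthalene-1,6(2H,7H)-dione
Conditions: N-tosyl-(Sa)-binam-L-prolinamide (cat.), PhCO2H (cat.), neat, 22 °C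
Reagents that add atoms: none
Why: Hajos–Parrish–Eder–Sauer–Wiechert aldol condensation: the L-proline-derived enamine picks one of the two enantiotopic ring carbonyls and fixes the quaternary carbon C8a as S (later C1). The remote methyl group lies far from the reacting centres.

Step 4
Reactants: 5 (3R,8aS)-3,8a-dimethyl-3,4,8,8a-tetrahydronaphthalene-1,6(2H,7H)-dione
Product: 6 C1 (E)-tosylhydrazone of enedione 5
Conditions: TsNHNH2 (1.0 equiv), EtOH, 23 °C
Reagents that add atoms: 4-methylbenzenesulfonohydrazide, Cc1ccc(cc1)S(=O)(=O)NN
Why: Condensation at the saturated C1 carbonyl, the more electrophilic one in this type of enedione (same order as in ketalisation and borohydride reduction); the C6 carbonyl is a conjugated, β,β-disubstituted enone. The sulfonamide nitrogen settles anti to the quaternary carbon, as the next step needs.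

Step 5
Reactants: 6 C1 (E)-tosylhydrazone of enedione 5
Product: 8 6α-isopropyl-3α,8aβ-dimethyl-3,4,6,7,8,8a-hexahydronaphthalen-6β-ol (double bonds C1=C2 and C4a=C5), via carbinol hydrazone 7 (not isolated)
Conditions: i-PrLi (5 equiv), TMEDA, Et2O, −78 °C to 0 °C; H2O
Reagents that add atoms: isopropyllithium, [Li]C(C)C
Why: 1,2-Addition of the alkyllithium to the enone is followed in the same flask by the Shapiro reaction (second deprotonation at C2, loss of sulfinate and N2, protonation on quench). Attack at C6 from the α face, axial and anti to the angular methyl group, sets the tertiary carbinol (later C4) with OH β.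

Step 6
Reactants: 8 6α-isopropyl-3α,8aβ-dimethyl-3,4,6,7,8,8a-hexahydronaphthalen-6β-ol
Product: 9 6α-isopropyl-3α,8aβ-dimethyl-cis-decal-1-ene-4aβ,5β,6β-triol
Conditions: OsO4 (1.05 equiv), TMEDA, CH2Cl2, −78 °C; then aq Na2SO3, THF, 60 °C
Reagents that add atoms: osmium tetroxide, O=[Os](=O)(=O)=O
Why: Hydrogen-bond-directed dihydroxylation by the OsO4–diamine complex: the C6 hydroxyl steers the reagent to the β face of the adjacent C4a=C5 bond, whose α face is also screened by the pseudoaxial isopropyl group. Syn addition sets C4a and C5, and the undirected, neopentyl C1=C2 bond should stay intact.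

Step 7
Reactants: 9 6α-isopropyl-3α,8aβ-dimethyl-cis-decal-1-ene-4aβ,5β,6β-triol
Product: 10 5β-mesylate of triol 9
Conditions: MsCl (1.2 equiv), Et3N, CH2Cl2, −20 °C
Reagents that add atoms: methanesulfonyl chloride, CS(=O)(=O)Cl
Why: Mesylation via sulfene reaches only the secondary C5 hydroxyl; the two tertiary hydroxyls do not react at this temperature.

Step 8
Reactants: 10 5β-mesylate of triol 9
Product: 11 4β-hydroxy-8α-methyl-5α-H-dauc-9-en-6-one (trans-fused hydroazulenone)
Conditions: LiClO4, CaCO3, THF, 50 °C
Reagents that add atoms: none
Why: Lithium-assisted ionisation of the C5–OMs bond is concerted with a suprafacial 1,2-shift of C8a from C4a to C5 and formation of the C4a carbonyl (semipinacol rearrangement of a vicinal diol monosulfonate), and CaCO3 takes up the acid. The closest known reaction type is the pinacol-type conversion of decalin-diol monosulfonates into hydroazulenones, equivalent to the A-nor-B-homo rearrangement of steroids. No end-to-end cyclisation is involved: the one shift closes five-membered ring A through the new C8a–C5 bond via a three-centre transition state and at the same time widens ring D by one atom into seven-membered ring B. In the cis-decalin chair that places the isopropyl group equatorial, the mesylate is equatorial and antiperiplanar to the C4a–C8a bond, so the reactive conformer is the ground state. C5 is inverted, so the β-mesylate becomes the α-hydrogen of a trans ring fusion; C8a migrates with retention and becomes C1, and the C6 carbinol is carried over unchanged as C4. The selectivity needed is C8a over C7, because the C6–C7 bond is also antiperiplanar and has its own hydroxyl; C8a should win because it is fully substituted and allylic, hence better at bearing positive charge in the transition state, and because its shift breaks the congested bond between two fully substituted carbons. Epoxide formation and elimination are excluded, since both hydroxyls are gauche to the mesylate and neither C4a nor C6 carries hydrogen. The neutral medium protects the aldol product from retro-aldol cleavage and from epimerisation at C5.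

Step 9
Reactants: 11 4β-hydroxy-8α-methyl-5α-H-dauc-9-en-6-one
Product: 12 4β-hydroxydauca-7,9-dien-6-one
Conditions: IBX, 4-methoxypyridine N-oxide, DMSO, 25 °C
Reagents that add atoms: none
Why: IBX dehydrogenation of the ketone through its enol; only C7–C8 can be desaturated because C1 and C4 next to C5 are fully substituted. The C8–H is also allylic, and the product cannot be oxidised further. The C8 stereocentre vanishes, so both methyl epimers converge on one dienone.

Step 10
Reactants: 12 4β-hydroxydauca-7,9-dien-6-one
Product: 13 9α,10α-epoxy-4β-hydroxydauc-7-en-6-one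
Conditions: mCPBA, CH2Cl2, 0 °C to 23 °C
Reagents that add atoms: 3-chloroperoxybenzoic acid, OOC(=O)c1cccc(Cl)c1
Why: Peracid epoxidation of a linear dienone takes place at the more electron-rich γ,δ bond (C9=C10), as with steroidal 4,6-dien-3-ones. The axial C1 methyl group blocks the β face, so oxygen reaches C10 from the α face.

Step 11
Reactants: 13 9α,10α-epoxy-4β-hydroxydauc-7-en-6-one
Product: 14 4β,10α-dihydroxydauc-8-en-6-one
Conditions: SmI2 (2.5 equiv), THF–MeOH, −78 °C
Reagents that add atoms: none
Why: Two-electron reduction of the vinylogous epoxy ketone by divalent samarium cleaves the C9–O bond and gives a dienolate that is protonated kinetically at C7, which leaves C8=C9 out of conjugation. The C10–O bond is untouched, so C10 keeps its α oxygen.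

Step 12
Reactants: 14 4β,10α-dihydroxydauc-8-en-6-one
Product: 15 dauc-8-ene-4β,6α,10α-triol
Conditions: Me4NBH(OAc)3, MeCN–AcOH, −30 °C
Reagents that add atoms: none
Why: Evans–Saksena reduction: the C4 hydroxyl exchanges onto boron and delivers hydride through a six-membered transition state to the β face of C6, giving the 1,3-anti diol (6α-OH). The C10 hydroxyl would need a seven-membered array across the trans ring fusion.

Step 13
Reactants: 15 dauc-8-ene-4β,6α,10α-triol; 16 3,4-dimethoxybenzoyl chloride
Product: 17 4β,10α-dihydroxydauc-8-en-6α-yl 3,4-dimethoxybenzoate
Conditions: 16 (1.1 equiv), Et3N, DMAP (cat.), CH2Cl2, 0 °C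
Reagents that add atoms: none
Why: Acylation of the equatorial C6 hydroxyl; the C10 hydroxyl is axial and neopentyl and the C4 hydroxyl is tertiary, so one equivalent of acid chloride should stop at the monoester.

Step 14
Reactants: 18 (Z)-2-methylbut-2-enoic acid (angelic acid)
Product: 19 angelic 2,4,6-trichlorobenzoic anhydride
Conditions: 2,4,6-trichlorobenzoyl chloride, Et3N, toluene, 23 °C; filtration
Reagents that add atoms: 2,4,6-trichlorobenzoyl chloride, O=C(Cl)c1c(Cl)cc(Cl)cc1Cl
Why: Formation of a Yamaguchi-type mixed anhydride; no nucleophilic catalyst is present, so the Z double bond should not isomerise.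

Step 15
Reactants: 17 4β,10α-dihydroxydauc-8-en-6α-yl 3,4-dimethoxybenzoate; 19 angelic 2,4,6-trichlorobenzoic anhydride
Product: 20 (3R,3aS,4S,8R,8aS)-3-hydroxy-6,8a-dimethyl-8-[(Z)-2-methylbut-2-enoyloxy]-3-(propan-2-yl)-1,2,3,3a,4,5,8,8a-octahydroazulen-4-yl 3,4-dimethoxybenzoate
Conditions: 19 (3 equiv), toluene, 80 °C
Reagents that add atoms: none
Why: Thermal acyl transfer from the mixed anhydride: the alcohol attacks the open angeloyl carbonyl and not the aroyl carbonyl flanked by two chlorine atoms. The absence of DMAP avoids addition–elimination isomerisation to the tiglate, and the tertiary C4 hydroxyl does not react.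

## Compound list

1 | 5-methylcyclohexane-1,3-dione | CC1CC(=O)CC(=O)C1 | starting material
2 | 2,5-dimethylcyclohexane-1,3-dione | CC1CC(=O)C(C)C(=O)C1 | intermediate
3 | but-3-en-2-one | CC(=O)C=C | starting material
4 | trans-2,5-dimethyl-2-(3-oxobutyl)cyclohexane-1,3-dione | CC(=O)CC[C@]1(C)C(=O)C[C@H](C)CC1=O | intermediate
5 | (3R,8aS)-3,8a-dimethyl-3,4,8,8a-tetrahydronaphthalene-1,6(2H,7H)-dione | O=C1C[C@H](C)CC2=CC(=O)CC[C@]12C | intermediate
6 | C1 (E)-tosylhydrazone of 5 | Cc1ccc(cc1)S(=O)(=O)N/N=C1\C[C@H](C)CC2=CC(=O)CC[C@]12C | intermediate
7 | 6β-hydroxy-6α-isopropyl carbinol of hydrazone 6 (not isolated) | CC(C)[C@]1(O)CC[C@]2(C)/C(=N/NS(=O)(=O)c3ccc(C)cc3)C[C@H](C)CC2=C1 | intermediate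
8 | 6α-isopropyl-3α,8aβ-dimethyl-3,4,6,7,8,8a-hexahydronaphthalen-6β-ol | CC(C)[C@]1(O)CC[C@]2(C)C=C[C@H](C)CC2=C1 | intermediate
9 | 6α-isopropyl-3α,8aβ-dimethyl-cis-decal-1-ene-4aβ,5β,6β-triol | CC(C)[C@]1(O)CC[C@]2(C)C=C[C@H](C)C[C@]2(O)[C@H]1O | intermediate
10 | 5β-mesylate of triol 9 | CC(C)[C@]1(O)CC[C@]2(C)C=C[C@H](C)C[C@]2(O)[C@H]1OS(C)(=O)=O | intermediate
11 | 4β-hydroxy-8α-methyl-5α-H-dauc-9-en-6-one | O=C1C[C@@H](C)C=C[C@@]2(C)CC[C@@](O)(C(C)C)[C@H]12 | intermediate
12 | 4β-hydroxydauca-7,9-dien-6-one | O=C1C=C(C)C=C[C@@]2(C)CC[C@@](O)(C(C)C)[C@H]12 | intermediate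
13 | 9α,10α-epoxy-4β-hydroxydauc-7-en-6-one | O=C1C=C(C)[C@H]2O[C@H]2[C@@]3(C)CC[C@@](O)(C(C)C)[C@H]13 | intermediate
14 | 4β,10α-dihydroxydauc-8-en-6-one | O[C@@H]1C=C(C)CC(=O)[C@@H]2[C@]1(C)CC[C@@]2(O)C(C)C | intermediate
15 | dauc-8-ene-4β,6α,10α-triol | O[C@@H]1C=C(C)C[C@H](O)[C@@H]2[C@]1(C)CC[C@@]2(O)C(C)C | intermediate
16 | 3,4-dimethoxybenzoyl chloride | COc1ccc(cc1OC)C(Cl)=O | starting material
17 | 4β,10α-dihydroxydauc-8-en-6α-yl 3,4-dimethoxybenzoate | O[C@@H]1C=C(C)C[C@H](OC(=O)c2ccc(OC)c(OC)c2)[C@@H]2[C@]1(C)CC[C@@]2(O)C(C)C | intermediate
18 | (Z)-2-methylbut-2-enoic acid | C/C=C(/C)C(O)=O | starting material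
19 | angelic 2,4,6-trichlorobenzoic anhydride | C/C=C(/C)C(=O)OC(=O)c1c(Cl)cc(Cl)cc1Cl | intermediate
20 | 10α-angeloyloxy-6α-veratroyloxydauc-8-en-4β-ol (target) | C/C=C(/C)C(=O)O[C@@H]1C=C(C)C[C@H](OC(=O)c2ccc(OC)c(OC)c2)[C@@H]2[C@]1(C)CC[C@@]2(O)C(C)C | target

## Step count and least certain steps

Total step count: 15. Longest linear sequence: 14 (steps 1–13 and 15). Step 14 is a one-step side branch.

**Step 8 (key step).**
- The most likely failure is competing migration of C7, pushed by the C6 hydroxyl, because the C6–C7 bond is equally well aligned with the leaving group.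
- Slow ionisation of a mesylate flanked by two oxygenated carbons is the second risk.
- The fallback removes the second donor and sets out from 10.
- Monosilylation of the less congested C6 hydroxyl (TMSOTf, 2,6-lutidine, −78 °C) should give the silyl ether mesylate F1. The C4a hydroxyl is spared because it sits next to the quaternary carbon.
- In F1 only the C4a hydroxyl can drive a shift, so the same conditions should lead to the silyl ether ketone F2.
- Mild acid methanolysis of F2 returns to the route at 11.

**Step 4.**
- The most likely failure is poor discrimination between the two carbonyl groups. The saturated one is more electrophilic but neopentyl, so condensation at the enone or at both sites may compete.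
- The fallback sets out from 5 and replaces condensation by reduction and elimination.
- NaBH4 in EtOH at 0 °C reduces the saturated ketone selectively to the hydroxy enone F3.
- Syn dehydration with the Burgess reagent in toluene gives the dienone F4.
- 1,2-Addition of i-PrMgCl in the presence of CeCl3 rejoins the route at 8. This also removes the strongly basic alkyllithium from the carbonyl addition.

**Step 5.**
- The most likely failures are enolisation of the enone by the basic reagent and poor facial selectivity. A branched nucleophile may prefer the pseudoequatorial approach from the β face.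
- The fallback sets out from 6 and uses the product of β attack instead of discarding it.
- The epimeric dienol F5 is dihydroxylated as in step 6. Its own hydroxyl now directs to the α face, which gives the all-α triol F6.
- The derived mesylate F7 is a trans-decalin chair with the same antiperiplanar alignment, and it should rearrange under the conditions of step 8 to the cis-fused aldol F8.
- Catalytic KOt-Bu in t-BuOH–THF at 0 °C then opens F8 reversibly by retro-aldol cleavage to the diketone F9, which closes again.
- In F8 the isopropyl group is syn to the C1 methyl group on ring A, whereas in 11 it is anti. Both isomers keep the hydroxyl cis to the acyl carbon, so the equilibrium should drain into 11, where the route is rejoined.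

**Step 6.**
- The most likely failure is loss of facial control, because the β face is next to the angular methyl group. Oxidation of the C1=C2 bond is a lesser risk.
- The fallback sets out from 8 and installs the two oxygens one after the other.
- Hydroxyl-directed epoxidation with VO(acac)2 and t-BuOOH gives the β-epoxide F10.
- LiBr-catalysed insertion of CO2 proceeds by bromide opening at C5 and closure with a second inversion, hence overall retention. It gives the cis cyclic carbonate F11.
- K2CO3 in MeOH releases 9.

**Step 15.**
- The most likely failures are very slow acylation of the axial, neopentyl C10 hydroxyl and Z-to-E isomerisation on prolonged heating.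
- The fallback sets out from 17 and builds the double bond on the ester.
- DCC/DMAP coupling with 2-[bis(2,2,2-trifluoroethoxy)phosphoryl]propanoic acid gives the phosphonate ester F12.
- Still–Gennari olefination with acetaldehyde (KHMDS, 18-crown-6, THF, −78 °C) forms the Z-alkene and arrives at 20.

## Further compounds

F1 | step 8 | 6-O-trimethylsilyl ether of mesylate 10 | CC(C)[C@]1(O[Si](C)(C)C)CC[C@]2(C)C=C[C@H](C)C[C@]2(O)[C@H]1OS(C)(=O)=O
F2 | step 8 | 4-O-trimethylsilyl ether of ketone 11 | O=C1C[C@@H](C)C=C[C@@]2(C)CC[C@@](O[Si](C)(C)C)(C(C)C)[C@H]12
F3 | step 4 | 1β-hydroxy-3α,8aβ-dimethyl enone (C1 alcohol of 5) | O[C@H]1C[C@H](C)CC2=CC(=O)CC[C@]12C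
F4 | step 4 | 3α,8aβ-dimethyl-4,7,8,8a-tetrahydronaphthalen-6(3H)-one (C1=C2 and C4a=C5) | O=C1CC[C@]2(C)C=C[C@H](C)CC2=C1
F5 | step 5 | 6-epimer of dienol 8 (6α-OH, 6β-isopropyl) | CC(C)[C@@]1(O)CC[C@]2(C)C=C[C@H](C)CC2=C1
F6 | step 5 | 6β-isopropyl-trans-decal-1-ene-4aα,5α,6α-triol | CC(C)[C@@]1(O)CC[C@]2(C)C=C[C@H](C)C[C@@]2(O)[C@@H]1O
F7 | step 5 | 5α-mesylate of triol F6 | CC(C)[C@@]1(O)CC[C@]2(C)C=C[C@H](C)C[C@@]2(O)[C@@H]1OS(C)(=O)=O
F8 | step 5 | cis-fused aldol (5β-H, 4α-OH, 4β-isopropyl isomer of 11) | O=C1C[C@@H](C)C=C[C@@]2(C)CC[C@](O)(C(C)C)[C@@H]12
F9 | step 5 | 3,6-dimethyl-3-(4-methyl-3-oxopentyl)cyclohept-4-en-1-one (open diketone) | O=C1C[C@@H](C)C=C[C@@](C)(CCC(=O)C(C)C)C1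
F10 | step 6 | 4aβ,5β-epoxide of dienol 8 | CC(C)[C@]1(O)CC[C@]2(C)C=C[C@H](C)C[C@@]23O[C@@H]13
F11 | step 6 | 4aβ,5β-cyclic carbonate of triol 9 | CC(C)[C@]1(O)CC[C@]2(C)C=C[C@H](C)C[C@@]23OC(=O)O[C@@H]13
F12 | step 15 | 10-O-{2-[bis(2,2,2-trifluoroethoxy)phosphoryl]propanoyl} derivative of 17 | CC(C(=O)O[C@@H]1C=C(C)C[C@H](OC(=O)c2ccc(OC)c(OC)c2)[C@@H]2[C@]1(C)CC[C@@]2(O)C(C)C)P(=O)(OCC(F)(F)F)OCC(F)(F)F
A1 | alternative 1 | cyclopentane diene triol (metathesis precursor) | O[C@H](C=C)[C@@]1(C)CC[C@@](O)(C(C)C)[C@@H]1[C@@H](O)CC(C)=C
A2 | alternative 2 | 4-hydroxy-3,6-dimethyl-3-(4-methyl-3-oxopentyl)cyclohept-5-en-1-one (aldol precursor) | O[C@@H]1C=C(C)CC(=O)C[C@]1(C)CCC(=O)C(C)C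
A3 | alternative 3 | trans-hydrindenone lacking C7 (homologation precursor) | O[C@@H]1C=C(C)C(=O)[C@@H]2[C@]1(C)CC[C@@]2(O)C(C)C
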